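**Plan**

1. Numbering: C1(=O) lies between C2(OMe) and C6(octadecyl); C3–H, C4(=O) and C5–H complete the ring. The quinone is taken back to hydroquinone 12 (redox). The ring is then cut at C4–C3, the bond from the carbonyl carbon to the CH beside the methoxy-bearing carbon (retro-6π), and re-closed as the C4–C1 bond of a four-membered ring (retro-4π), giving cyclobutenone 9.
2. 9 is cut at C1–C2 into 1-methoxyvinyllithium (C2, C3, OMe) and 3-octadecylcyclobutene-1,2-dione 6 (C1, C4, C5, C6). 6 goes back to diisopropyl squarate and an octadecyl Grignard reagent.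
3. Forward: the purchased four-membered ring receives the chain (step 1), exchanges its isopropoxy group for H (step 2), takes up the methoxyvinyl unit (step 3) and is expanded thermally to the six-membered ring (step 4). Oxidation ends the route (step 5).
4. Enabling feature: the para pair of ring oxygens with the enol-ether unit C2(OMe)=C3H beside C1. C1 is a masked tertiary carbinol, C4 a masked ketene carbon and C2=C3 a masked vinyl group, so every ring substituent is placed before the six-membered ring exists.
5. Stereochemistry: the target has no stereocentre; the carbinol centre of 9 is racemic and is erased on aromatisation.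

Key step: step 4

Remark: the SMILES is read as achiral 2-methoxy-6-octadecylcyclohexa-2,5-diene-1,4-dione. Octadecylmagnesium chloride (C18H37MgCl) is taken as the purchasable THF solution.

**Route**

Step 1
Reactants: 1 diisopropyl squarate; 2 octadecylmagnesium chloride
Product: 4 3-isopropoxy-4-octadecylcyclobut-3-ene-1,2-dione, via squarate adduct 3 (not isolated)
Conditions: THF, −78 → −20 °C; 1 M HCl quench; then conc. HCl (cat.), CH2Cl2, rt
Reagents that add atoms: water (O)
Why: Grignard 1,2-addition to one of the two equivalent carbonyls of the squarate, then acid ionisation of the tertiary allylic hydroxyl, water capture at the distal isopropoxy carbon and loss of isopropanol (the standard squarate to 3-alkoxy-4-alkylcyclobutenedione transposition) should give 4, which has no stereocentre.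

Step 2
Reactants: 4 3-isopropoxy-4-octadecylcyclobut-3-ene-1,2-dione
Product: 6 3-octadecylcyclobut-3-ene-1,2-dione, via hydroxycyclobutenone 5 (not isolated)
Conditions: LiAlH(OtBu)3, THF, −78 → −20 °C; then 6 M HCl, CH2Cl2, rt
Reagents that add atoms: none
Why: The mild hydride should reduce only the ketone-like carbonyl beside the isopropoxy-bearing carbon (the other is a vinylogous ester), and acid should then drive an α-ketol-type 1,2-hydride shift onto the protonated vinylogous ester and β-elimination of isopropanol to the conjugated ene-dione, a reduction/acid-transposition sequence of the kind used to convert 3-alkoxy-4-alkylcyclobutenediones into monosubstituted cyclobutenediones.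

Step 3
Reactants: 6 3-octadecylcyclobut-3-ene-1,2-dione; 7 methyl vinyl ether
Product: 9 (±)-4-hydroxy-4-(1-methoxyvinyl)-3-octadecylcyclobut-2-en-1-one, via 1-methoxyvinyllithium 8 (not isolated)
Conditions: 7, t-BuLi, THF, −78 → 0 °C; then added to 6, THF, −78 °C; aq. NH4Cl; Et3N-washed SiO2
Reagents that add atoms: none
Why: Alkenyllithium 1,2-addition to a cyclobutenedione should occur at the carbonyl flanked by the octadecyl-bearing carbon, because the other carbonyl is the vinylogous partner of the alkyl-donor-substituted alkene carbon and is deactivated, the in-plane chain hardly shields its neighbour on the flat ring, and the adduct keeps the better-stabilised β-alkyl enone; the carbinol centre forms as a racemate.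

Step 4
Reactants: 9 (±)-4-hydroxy-4-(1-methoxyvinyl)-3-octadecylcyclobut-2-en-1-one
Product: 12 2-methoxy-6-octadecylbenzene-1,4-diol, via dienylketene 10 (not isolated), via cyclohexadienone 11 (not isolated)
Conditions: p-xylene (degassed, 0.02 M), reflux (138 °C), Ar
Reagents that add atoms: none
Why: Heating should open the cyclobutenone by conrotatory 4π electrocyclic cleavage of the bond between the carbonyl carbon and the carbinol carbon, giving dienylketene 10 in which the hydroxyl has rotated outward and the 1-methoxyvinyl group inward, so that the ketene carbon and the vinyl CH2 terminus sit cis across the new C=C bond. A disrotatory 6π electrocyclisation of this triene (ketene C=C, central C=C, vinyl C=C) then joins the ketene carbon to the CH2 terminus and closes the only six-membered ring of the target as cyclohexadienone 11, which enolises irreversibly to hydroquinone 12. The closest known reaction type is the Moore rearrangement of 4-alkenyl-4-hydroxycyclobutenones to hydroquinones. No stereocentre is formed, and the racemic centre of 9 disappears. The step needs torquoselectivity (an inward hydroxyl would trap the ketene as a butenolide) and regiocontrol: the first is secured by the strong preference of the donor hydroxyl for outward rotation, the second by the fact that all six ring carbons and their substituents are already connected in 9 in the required order, so only one constitution can result.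

Step 5
Reactants: 12 2-methoxy-6-octadecylbenzene-1,4-diol
Product: 13 2-methoxy-6-octadecylcyclohexa-2,5-diene-1,4-dione
Conditions: Ag2O, Na2SO4, Et2O, rt (crude 12 used directly)
Reagents that add atoms: none
Why: Two-electron oxidation of an electron-rich hydroquinone to the p-benzoquinone with Ag2O is routine and should leave the vinylogous-ester methoxy group and the saturated chain untouched.

**Compound list**

1 | diisopropyl squarate (3,4-diisopropoxycyclobut-3-ene-1,2-dione) | CC(C)OC1=C(OC(C)C)C(=O)C1=O | starting material
2 | octadecylmagnesium chloride | CCCCCCCCCCCCCCCCCC[Mg]Cl | starting material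
3 | 4-hydroxy-2,3-diisopropoxy-4-octadecylcyclobut-2-en-1-one (squarate adduct, racemic) | CCCCCCCCCCCCCCCCCCC1(O)C(=O)C(OC(C)C)=C1OC(C)C | intermediate
4 | 3-isopropoxy-4-octadecylcyclobut-3-ene-1,2-dione | CCCCCCCCCCCCCCCCCCC1=C(OC(C)C)C(=O)C1=O | intermediate
5 | 4-hydroxy-3-isopropoxy-2-octadecylcyclobut-2-en-1-one (racemic) | CCCCCCCCCCCCCCCCCCC1=C(OC(C)C)C(O)C1=O | intermediate
6 | 3-octadecylcyclobut-3-ene-1,2-dione | CCCCCCCCCCCCCCCCCCC1=CC(=O)C1=O | intermediate
7 | methyl vinyl ether | COC=C | starting material
8 | 1-methoxyvinyllithium | [Li]C(=C)OC | intermediate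
9 | (±)-4-hydroxy-4-(1-methoxyvinyl)-3-octadecylcyclobut-2-en-1-one | CCCCCCCCCCCCCCCCCCC1=CC(=O)C1(O)C(=C)OC | intermediate
10 | (3E)-4-hydroxy-5-methoxy-3-octadecylhexa-1,3,5-trien-1-one (dienylketene) | O=C=C/C(CCCCCCCCCCCCCCCCCC)=C(O)\C(=C)OC | intermediate
11 | 4-hydroxy-5-methoxy-3-octadecylcyclohexa-2,4-dien-1-one | CCCCCCCCCCCCCCCCCCC1=CC(=O)CC(OC)=C1O | intermediate
12 | 2-methoxy-6-octadecylbenzene-1,4-diol | CCCCCCCCCCCCCCCCCCc1cc(O)cc(OC)c1O | intermediate
13 | 2-methoxy-6-octadecylcyclohexa-2,5-diene-1,4-dione | CCCCCCCCCCCCCCCCCCC1=CC(=O)C=C(OC)C1=O | target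

**Summary**

Total step count: 5. Longest linear sequence: 5 steps (1 → 4 → 6 → 9 → 12 → 13).

Steps most likely to fail:

1. Step 3. The alkenyllithium may add at the wrong carbonyl or at both, or act as a base on the sensitive ene-dione, so that regiocontrol is lost. The fallback sets out from 1 and comes back at 9; it lets an alkoxy group dictate each addition.
   - Reduction of 1 with LiAlH(OtBu)3 (THF, −78 °C) should give the hydride adduct 4-hydroxy-2,3-diisopropoxycyclobut-2-en-1-one F1. Conc. HCl in CH2Cl2 should convert it, by the transposition of step 1, into 3-isopropoxycyclobut-3-ene-1,2-dione F2.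
   - Reagent 8 should add to F2 only at the ketone-like carbonyl beside the isopropoxy-bearing carbon, giving 4-hydroxy-3-isopropoxy-4-(1-methoxyvinyl)cyclobut-2-en-1-one F3. Silylation (Me3SiCl, Et3N) gives 3-isopropoxy-4-(1-methoxyvinyl)-4-(trimethylsilyloxy)cyclobut-2-en-1-one F4.
   - 1,2-Addition of 2 to the remaining carbonyl (THF, −78 °C) gives 3-isopropoxy-4-(1-methoxyvinyl)-1-octadecyl-4-(trimethylsilyloxy)cyclobut-2-en-1-ol F5. Brief contact with moist, oxalic-acid-doped silica gel should ionise it and expel isopropanol (Stork–Danheiser-type transposition) to give 4-(1-methoxyvinyl)-3-octadecyl-4-(trimethylsilyloxy)cyclobut-2-en-1-one F6.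
   - Bu4NF/AcOH in THF at 0 °C then frees 9.

2. Step 4. The ketene may be consumed before electrocyclisation (dimerisation, lactonisation after inward rotation of the hydroxyl), or the enol ether may be lost at 138 °C. The fallback sets out from 2 and comes back at 13; it builds on a preformed arene instead of a ring expansion.
   - Purchased 2-bromo-6-methoxyphenol is benzylated (BnBr, K2CO3, DMF) to 2-(benzyloxy)-1-bromo-3-methoxybenzene F7.
   - Kumada coupling of F7 with 2 (Ni(dppp)Cl2 cat., THF, reflux) should give 2-(benzyloxy)-1-methoxy-3-octadecylbenzene F8.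
   - Hydrogenolysis (H2, Pd/C, EtOAc) gives 2-methoxy-6-octadecylphenol F9.
   - Teuber oxidation with ON(SO3K)2 (KH2PO4, acetone/water) at the free para position should give 13 directly.

3. Step 2. Over-reduction, incomplete acid transposition or nucleophilic ring cleavage of the monosubstituted ene-dione may erode the material. The fallback sets out from 4 and comes back at 6; it replaces hydride delivery to a carbonyl by reduction of a vinylogous acid chloride.
   - Acid hydrolysis of 4 (6 M HCl, THF, reflux) should give 3-hydroxy-4-octadecylcyclobut-3-ene-1,2-dione F10.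
   - Oxalyl chloride with catalytic DMF (CH2Cl2, rt) converts it into 3-chloro-4-octadecylcyclobut-3-ene-1,2-dione F11.
   - Palladium-catalysed hydrodechlorination with Bu3SnH (Pd(PPh3)4 cat., THF, rt) should give 6.

**Further compounds**

F1 | step 3 | 4-hydroxy-2,3-diisopropoxycyclobut-2-en-1-one | CC(C)OC1=C(OC(C)C)C(O)C1=O
F2 | step 3 | 3-isopropoxycyclobut-3-ene-1,2-dione | CC(C)OC1=CC(=O)C1=O
F3 | step 3 | 4-hydroxy-3-isopropoxy-4-(1-methoxyvinyl)cyclobut-2-en-1-one (racemic) | O=C1C=C(OC(C)C)C1(O)C(=C)OC
F4 | step 3 | 3-isopropoxy-4-(1-methoxyvinyl)-4-(trimethylsilyloxy)cyclobut-2-en-1-one (racemic) | O=C1C=C(OC(C)C)C1(O[Si](C)(C)C)C(=C)OC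
F5 | step 3 | 3-isopropoxy-4-(1-methoxyvinyl)-1-octadecyl-4-(trimethylsilyloxy)cyclobut-2-en-1-ol (mixture of diastereomers) | CCCCCCCCCCCCCCCCCCC1(O)C=C(OC(C)C)C1(O[Si](C)(C)C)C(=C)OC
F6 | step 3 | 4-(1-methoxyvinyl)-3-octadecyl-4-(trimethylsilyloxy)cyclobut-2-en-1-one (racemic) | CCCCCCCCCCCCCCCCCCC1=CC(=O)C1(O[Si](C)(C)C)C(=C)OC
F7 | step 4 | 2-(benzyloxy)-1-bromo-3-methoxybenzene | COc1cccc(Br)c1OCc1ccccc1
F8 | step 4 | 2-(benzyloxy)-1-methoxy-3-octadecylbenzene | CCCCCCCCCCCCCCCCCCc1cccc(OC)c1OCc1ccccc1
F9 | step 4 | 2-methoxy-6-octadecylphenol | CCCCCCCCCCCCCCCCCCc1cccc(OC)c1O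
F10 | step 2 | 3-hydroxy-4-octadecylcyclobut-3-ene-1,2-dione | CCCCCCCCCCCCCCCCCCC1=C(O)C(=O)C1=O
F11 | step 2 | 3-chloro-4-octadecylcyclobut-3-ene-1,2-dione | CCCCCCCCCCCCCCCCCCC1=C(Cl)C(=O)C1=O
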